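## Retrosynthetic overview
1. Tuberatolide B comes from removing an aryl TBS group from 12. Compound 12 forms by a Pd-catalysed decarboxylative asymmetric allylic alkylation (AAA) in which the aromatic furan-2-olate of butenolide 11 is alkylated at C5. This dearomatisation of the furan sets the γ-centre (R) and joins it to the E-allylic carbonate 7.
2. Carbonate 7 comes from (S)-alcohol 6, which is obtained by chiral resolution of (±)-5. Alcohol 5 comes from SeO2 oxidation of chromene 4. Chromene 4 forms by an o-quinone-methide/oxa-6π condensation of phenol 3 (from toluhydroquinone 1) with citral (2).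
3. Butenolide 11 comes from Negishi coupling of 3-iodofuranone 9 (from 2(5H)-furanone 8) with the homoprenylzinc reagent derived from bromide 10.
4. Ring order: the chromene ring is built first, from the phenol by dearomative oQM formation and 6π closure. The furanone ring is bought, and its C5 stereocentre is created last, by the key dearomative allylation.

Assumptions: commercial citral is an E/Z mixture, which converges to the same chromene. Absolute configuration of the resolved peak and the Trost-ligand enantiomer are confirmed against natural tuberatolide B data.

## Route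

**Step 1**
Reactants: 1 (2-methylbenzene-1,4-diol)
Product: 3 (4-(tert-butyldimethylsilyloxy)-2-methylphenol)
Conditions: TBSCl (1.0 equiv), imidazole, DMF, 0 °C → rt
Reagents that add atoms: TBSCl, CC(C)(C)[Si](C)(C)Cl
Why: Silylation (protecting-group installation) occurs at the less hindered 4-OH, leaving the OH ortho to the methyl free so that chromene formation later occurs on the correct side (8-methyl, 6-O). No stereocentre is formed.

**Step 2**
Reactants: 3 and 2 (citral, (2E)-3,7-dimethylocta-2,6-dienal)
Product: 4 ((±)-TBS ether of 2,8-dimethyl-2-(4-methylpent-3-enyl)-2H-chromen-6-ol)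
Conditions: citral (1.5 equiv), ethylenediamine diacetate (10 mol %), toluene, 110 °C, Dean–Stark
Reagents that add atoms: none beyond reactant 2
Why: Phenol ortho-alkylation by the enal-derived iminium gives an o-quinone methide, which is a dearomatised phenol. Oxa-6π-electrocyclisation then closes the 2H-chromene; this is the classic biomimetic chromene synthesis. C2 is formed as a racemate, and neral and geranial converge on the same product.

**Step 3**
Reactants: 4
Product: 5 ((±)-(E)-5-[6-(TBSO)-2,8-dimethyl-2H-chromen-2-yl]-2-methylpent-2-en-1-ol)
Conditions: SeO2 (10 mol %), TBHP (3 equiv), CH2Cl2, 0 °C → rt; then NaBH4, MeOH, 0 °C; E isomer isolated by AgNO3–silica chromatography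
Reagents that add atoms: tert-butyl hydroperoxide, CC(C)(C)OO (source of the new OH oxygen)
Why: Riley/Sharpless allylic oxidation (ene/[2,3] pathway) hits the trisubstituted isopropylidene alkene at the methyl trans to the chain. This gives the E-allylic alcohol, and NaBH4 reduces any over-oxidised enal. The disubstituted chromene alkene is far less reactive.

**Step 4**
Reactants: 5
Product: 6 ((S)-5, the (2S)-enantiomer)
Conditions: preparative chiral-phase SFC (Chiralpak IA, CO2/i-PrOH), collect the (S) enantiomer
Reagents that add atoms: none
Why: Resolution fixes the quaternary C2 stereocentre. C2 then survives because every later step is neutral to mildly acidic and at or below 50 °C, so no chromene ring-opening or ionisation occurs.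

**Step 5**
Reactants: 6
Product: 7 ((S,E)-methyl carbonate of 6)
Conditions: ClCO2Me, pyridine, DMAP (cat.), CH2Cl2, 0 °C
Reagents that add atoms: methyl chloroformate, COC(=O)Cl
Why: Acylation of the primary allylic alcohol gives the standard Tsuji–Trost electrophile, and C2 is untouched.

**Step 6**
Reactants: 8 (2(5H)-furanone)
Product: 9 (3-iodofuran-2(5H)-one)
Conditions: I2, pyridine, CH2Cl2, 0 °C → rt
Reagents that add atoms: iodine, II
Why: Johnson α-iodination of an enone (iodide addition, then elimination) installs the handle for α-alkylation.

**Step 7**
Reactants: 9 and 10 (5-bromo-2-methylpent-2-ene)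
Product: 11 (3-(4-methylpent-3-en-1-yl)furan-2(5H)-one)
Conditions: (i) 10, Zn dust, LiCl, I2 (cat.), THF, 40 °C to make the alkylzinc bromide; (ii) 9, Pd(PPh3)4 (5 mol %), THF, 50 °C
Reagents that add atoms: none beyond reactant 10
Why: Negishi sp3–sp2 coupling of a homoallylzinc reagent with an α-iodoenone builds the α-homoprenyl butenolide. The achiral product is the pronucleophile for the key step.

**Step 8 (key step)**
Reactants: 11 and 7
Product: 12 ((R)-5-[(E)-chain]-3-homoprenylfuran-2(5H)-one, TBS-protected tuberatolide B)
Conditions: Pd2(dba)3·CHCl3 (2.5 mol %), DACH-phenyl Trost ligand (7.5 mol %) of the enantiomeric series that gives the (R)-lactone, CH2Cl2, 25 °C, no added base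
Reagents that add atoms: none (the carbonate leaves as CO2 and MeOH)
Why: Proposed new method: Pd(0) ionises 7 to a 2-methyl-π-allyl. The methoxide released deprotonates 11 to the aromatic furan-2-olate, whose C5 attacks the less hindered allyl terminus, so the furan is dearomatised and the γ-centre forms enantioselectively under ligand control. Closest known reactions are Trost Pd-AAA of soft enolates and Stoltz decarboxylative allylation with 2-methylallyl groups, together with γ-selective vinylogous allylation of butenolides. Attack at C5 is favoured over the hindered α-carbon, and retention of the syn-allyl geometry gives the E-alkene.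

**Step 9**
Reactants: 12
Product: 13 (tuberatolide B)
Conditions: TBAF/AcOH (1:1), THF, 0 °C → rt (or HF·pyridine, pyridine, THF)
Reagents that add atoms: none
Why: Fluoride cleaves the aryl silyl ether under buffered conditions that avoid base-mediated racemisation of the acidic γ-H of the butenolide. All alkenes, the chromene and the lactone survive.

## Compound list
1 | 2-methylbenzene-1,4-diol | Cc1cc(O)ccc1O | starting material
2 | citral, (2E)-3,7-dimethylocta-2,6-dienal | CC(C)=CCC/C(C)=C/C=O | starting material
3 | 4-(TBSO)-2-methylphenol | Cc1cc(O[Si](C)(C)C(C)(C)C)ccc1O | intermediate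
4 | (±)-6-TBSO-2,8-dimethyl-2-(4-methylpent-3-enyl)-2H-chromene | CC(C)=CCCC1(C)C=Cc2cc(O[Si](C)(C)C(C)(C)C)cc(C)c2O1 | intermediate
5 | (±)-(E)-allylic alcohol | OC/C(C)=C/CCC1(C)C=Cc2cc(O[Si](C)(C)C(C)(C)C)cc(C)c2O1 | intermediate
6 | (S,E)-allylic alcohol | OC/C(C)=C/CC[C@@]1(C)C=Cc2cc(O[Si](C)(C)C(C)(C)C)cc(C)c2O1 | intermediate
7 | (S,E)-methyl carbonate | COC(=O)OC/C(C)=C/CC[C@@]1(C)C=Cc2cc(O[Si](C)(C)C(C)(C)C)cc(C)c2O1 | intermediate
8 | furan-2(5H)-one | O=C1C=CCO1 | starting material
9 | 3-iodofuran-2(5H)-one | O=C1OCC=C1I | intermediate
10 | 5-bromo-2-methylpent-2-ene | CC(C)=CCCBr | starting material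
11 | 3-(4-methylpent-3-en-1-yl)furan-2(5H)-one | CC(C)=CCCC1=CCOC1=O | intermediate
12 | TBS-protected tuberatolide B | CC(C)=CCCC1=C[C@@H](C/C(C)=C/CC[C@@]2(C)C=Cc3cc(O[Si](C)(C)C(C)(C)C)cc(C)c3O2)OC1=O | intermediate
13 | tuberatolide B | CC(C)=CCCC1=C[C@@H](C/C(C)=C/CC[C@@]2(C)C=Cc3cc(O)cc(C)c3O2)OC1=O | target

## Totals
Total steps: 9. Longest linear sequence: 7 (1 → 3 → 4 → 5 → 6 → 7 → 12 → 13, i.e. Steps 1, 2, 3, 4, 5, 8, 9).

## Three steps most likely to fail
1. **Step 8 (dearomative AAA)** may give poor ee, α-allylation, or Z-alkene from the anti-π-allyl.
   Fallback: run Step 8 with an achiral ligand (PPh3) on 7 to give separable γ-epimers, then isolate the (R) diastereomer by HPLC (C2 is already fixed).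
2. **Step 3 (SeO2 oxidation)** may give low yield, poor E/Z selectivity, or attack on the chromene.
   Fallback: install the oxidised terminus before chromene formation. Prepare (2E,6E)-8-acetoxy-3,7-dimethylocta-2,6-dienal from geranyl acetate by SeO2 oxidation and then oxidation of the primary alcohol. Condense it with phenol 3 in Step 2 and carry the acetate through, replacing Steps 3 and 5 with acetate methanolysis and carbonate formation.
3. **Step 4 (chiral resolution)** may give poor separation or scale limits, and assigning the correct enantiomer peak is uncertain.
   Fallback: replace it with an enantioselective C2 construction. Add the Grignard from a 4-pentenyl-type bromide to 2-methylchromone under Cu/Josiphos catalysis, then reduce the chromanone (NaBH4) and dehydrate to the chromene, before resuming at the SeO2 step.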